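**Retrosynthetic overview**

1. Target 32 ⇐ 29: the side-chain ketone is unmasked last from a C7 alkynyl carbinol (CO2-relayed alkyne hydration), after C1–OH has been inverted (oxidation, hydroxyl-directed reduction) and angeloylated; the carbinol comes from addition of an (R)-butynol acetylide to cycloheptanone 20.
2. 20 ⇐ 12: β-elimination opens the oxygen bridge of an 8-oxabicyclo[3.2.1]octan-3-one (the C4 enol expels the C6–O bond) and the freed C2–OH closes the γ-lactone; one hydrogenation then sets C6 and C3 and removes the C3 benzyl ester, and C4=O is deleted.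
3. Key disconnection (C2–C3 and C5–C6 together): a dirhodium-catalysed vinylcarbenoid (4+3) annulation (cyclopropanation/Cope) that dearomatises 2-methylfuran. It is possible because the oxygen-bearing C2 and the methyl-bearing C6 are 1,4-related in the cycloheptane: C6–C7–C1–C2 plus the lactone oxygen are the five ring atoms of 2-methylfuran, and C3–C4–C5 is the three-carbon unit of the carbenoid.
4. Ring order: oxygen-bridged seven-membered carbocycle (step 3), then γ-lactone (step 8); the lactone α-carbon comes from (R)-lactate by alkylation at C3 of the β-keto ester left by the key step.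

Key step: step 3

**Remarks**

- Locants (target numbering, used for all intermediates): C1 (O-angelate), C2 (lactone O), C3 (ring-fusion CH), C4, C5 (CH2), C6 (CH–CH3), C7 (C–OH); C1′–C4′ = side chain on C7 (C1′ = C=O, C3′ = CHOH); Cα = lactone α-carbon. α = ring face carrying the C2–O bond, β = the other face. In the target C2–O, C3–Cα, C6–CH3 and C7–OH are α; C1–O and the C7 acyl group are β.
- Assumption: Rh2(S-PTAD)4 is taken to give the enantiomer drawn for 5–7; if the sense of induction is the opposite, Rh2(R-PTAD)4 is used.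

**Route**

Step 1
Reactants: 1 benzyl acetoacetate
Product: 2 benzyl 2-diazo-3-oxobutanoate
Conditions: p-ABSA, Et3N, MeCN, 0 °C to rt
Reagents that add atoms: 4-acetamidobenzenesulfonyl azide (p-ABSA), CC(=O)Nc1ccc(cc1)S(=O)(=O)N=[N+]=[N-]
Why: Regitz diazo transfer to the doubly activated methylene; no stereocentre is involved.

Step 2
Reactants: 2 benzyl 2-diazo-3-oxobutanoate
Product: 3 benzyl 3-[(tert-butyldimethylsilyl)oxy]-2-diazobut-3-enoate
Conditions: TBSOTf, Et3N, CH2Cl2, 0 °C
Reagents that add atoms: tert-butyldimethylsilyl trifluoromethanesulfonate, CC(C)(C)[Si](C)(C)OS(=O)(=O)C(F)(F)F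
Why: Soft enolisation and O-silylation of the acetyl group gives the 2-siloxyvinyl diazoacetate, a donor/acceptor vinylcarbenoid precursor; no stereocentre.

Step 3
Reactants: 3 benzyl 3-[(tert-butyldimethylsilyl)oxy]-2-diazobut-3-enoate; 4 2-methylfuran
Product: 7 benzyl (1S,5S)-3-hydroxy-5-methyl-8-oxabicyclo[3.2.1]octa-2,6-diene-2-carboxylate (enol form of the bicyclic β-keto ester), via cis-divinylcyclopropane 5 (not isolated), via silyl enol ether 6 (not isolated)
Conditions: Rh2(S-PTAD)4 (1 mol %), 4 (5 equiv), hexanes, slow addition of 3, −20 °C to rt; then TBAF, AcOH, THF, 0 °C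
Reagents that add atoms: none
Why: The rhodium carbenoid formed from 3 by loss of N2 cyclopropanates the unsubstituted C4=C5 bond of the furan, making the C2–C3 bond (and a temporary C1–C3 bond) of cis-divinylcyclopropane 5, whose Cope rearrangement through the obligatory boat transition state makes the C5–C6 bond, breaks the temporary bond and leaves silyl enol ether 6, which fluoride converts to 7. The closest known reaction type is the dirhodium-tetracarboxylate-catalysed tandem cyclopropanation/Cope rearrangement (formal (4+3) cycloaddition) of 2-siloxyvinyl diazoacetates with furans, N-acylpyrroles and acyclic dienes, for which Rh2(PTAD)4 catalysts give high enantioselectivity. Ring closures: the cyclopropane by [2+1] carbene transfer, the seven-membered carbocycle by the [3,3]-sigmatropic shift, which turns the furan oxygen into the one-atom bridge of an 8-oxabicyclo[3.2.1]octadiene. The new stereocentres are the bridgeheads C2 and C6: their relative configuration is fixed by the bridge, their absolute configuration by the chiral carboxylate ligands, which choose the furan face in the cyclopropanation. The step needs site selectivity for the unsubstituted furan double bond with first C–C bonding at the free α-carbon: the 2-methyl group shields the other double bond and stabilises the developing positive charge, so the ester-bearing carbenoid carbon becomes C3 (next to the bridgehead CH) and the vinyl CH2 bonds to the methyl-bearing carbon (C5–C6), while excess furan and the donor/acceptor carbenoid should suppress carbene dimerisation and furan ring-opening.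

Step 4
Reactants: 8 methyl (R)-lactate
Product: 9 methyl (2R)-2-[(trifluoromethanesulfonyl)oxy]propanoate
Conditions: Tf2O, 2,6-lutidine, CH2Cl2, −78 to 0 °C
Reagents that add atoms: trifluoromethanesulfonic anhydride, O=S(=O)(OS(=O)(=O)C(F)(F)F)C(F)(F)F
Why: O-sulfonylation leaves the stereocentre untouched and gives a very reactive, configurationally stable SN2 electrophile.

Step 5
Reactants: 7 bicyclic β-keto ester; 9 methyl (2R)-2-[(trifluoromethanesulfonyl)oxy]propanoate
Product: 10 benzyl 2-[(2R)-1-methoxy-1-oxopropan-2-yl]-5-methyl-3-oxo-8-oxabicyclo[3.2.1]oct-6-ene-2-carboxylate (bridgeheads as in 7; at the quaternary C3 the propanoate arm is α, the benzyl ester β)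
Conditions: NaH, THF, 0 °C; then 9, 0 °C to rt
Reagents that add atoms: none
Why: C-alkylation of a β-keto ester sodium enolate by an α-triflyloxy ester is a known SN2 process with clean inversion, so the (R)-triflate gives the (R)-configured arm (the lactone α-carbon of the target); the ester makes C3 the only nucleophilic carbon and the electrophile should enter axially on the face away from the C1=C7 bridge, which places the arm on the α-face at the new quaternary C3.

Step 6
Reactants: 10 alkylated bicyclic keto diester
Product: 11 the C1,C7-exo,exo-diol of 10 (both hydroxyls α)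
Conditions: OsO4 (2 mol %), NMO, acetone/H2O, rt
Reagents that add atoms: N-methylmorpholine N-oxide, C[N+]1([O-])CCOCC1; water, O
Why: Upjohn dihydroxylation: OsO4 adds to the strained C1=C7 bond from its exo face, which is the face of the oxygen bridge, so both new C–O bonds are α (cis to C2–O).

Step 7
Reactants: 11 bicyclic diol
Product: 12 the C1-O-tert-butyldiphenylsilyl ether of 11 with free C7–OH
Conditions: TBDPSCl (1.05 equiv), imidazole, DMF, 0 °C
Reagents that add atoms: tert-butyl(chloro)diphenylsilane, CC(C)(C)[Si](Cl)(c1ccccc1)c1ccccc1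
Why: Steric differentiation of the two secondary hydroxyls: C7–OH sits next to the methyl-bearing quaternary bridgehead C6, C1–OH next to the bridgehead CH, so the bulky silyl chloride should react at C1–OH (a minor regioisomer would be separated and recycled by desilylation).

Step 8
Reactants: 12 mono-silylated bicyclic diol
Product: 15 cis-fused lactone enone (C1 α-OTBDPS; C2–O/C3–Cα lactone on the α-face; C3 quaternary with β benzyl ester; C4 ketone; C5=C6 with 6-methyl; C7 α-OH), via bis(trimethylsilyl) ether 13 (not isolated), via dihydroxy diester 14 (not isolated)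
Conditions: TMSOTf (3.5 equiv), Et3N (5 equiv), CH2Cl2, −78 to 0 °C; then TsOH·H2O (0.2 equiv), wet THF, rt
Reagents that add atoms: none
Why: Silyl-triflate-promoted β-elimination is known for 8-oxabicyclo[3.2.1]octan-3-ones, and because C3 is quaternary the C4 ketone can form its enol silane only towards C5, which expels the silylated bridge oxygen from C6 and gives the C5=C6 enone with C2–OSiMe3; acidic desilylation then lets the C2 hydroxyl close the γ-lactone on the α-disposed methyl ester (cis fusion), acid rather than base being used so that the β-hydroxy β-keto ester is trapped before it can undergo retro-aldol cleavage.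

Step 9
Reactants: 15 lactone enone benzyl ester
Product: 17 saturated lactone ketone (C1 α-OTBDPS; cis-fused α-lactone with C3–H β; C4 ketone; C6 α-methyl; C7 α-OH), via β-keto acid 16 (not isolated)
Conditions: H2 (1 atm), Pd/C (10 % palladium on carbon), EtOAc, rt; then 45 °C
Reagents that add atoms: none
Why: One hydrogenation should do three things: the benzyl ester is hydrogenolysed and the β-keto acid loses CO2 on warming, the resulting enol being protonated at the ring-fusion carbon C3 on the exposed β-face (cis to H-2, the usual kinetic outcome for ring-fusion enols, hence the cis-fused lactone), and the C5=C6 bond takes up H2 from the β-face because C7–OH, the C1 silyl ether and the lactone all lie on the α-face, which puts the C6 methyl α.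

Step 10
Reactants: 17 saturated lactone ketone
Product: 19 C4-deoxygenated lactone alcohol (C1 α-OTBDPS; C7 α-OH), via tosylhydrazone 18 (not isolated)
Conditions: TsNHNH2, EtOH, 50 °C; evaporation; catecholborane, CHCl3, 0 °C; then NaOAc·3H2O, 60 °C
Reagents that add atoms: none
Why: Caglioti-type deoxygenation (hydride reduction of the tosylhydrazone, then loss of sulfinate and N2 from the diazene) replaces C4=O by CH2 under conditions that spare lactone and silyl ether; with the carbonyl gone the C3 ring-fusion centre can no longer epimerise.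

Step 11
Reactants: 19 lactone alcohol
Product: 20 C7 ketone (C1 α-OTBDPS; C6 α-methyl; cis-fused α-lactone)
Conditions: Dess–Martin periodinane, NaHCO3, CH2Cl2, rt
Reagents that add atoms: none
Why: Dess–Martin oxidation of the only free hydroxyl gives the C7 ketone; the now enolisable C6 centre is carried on at once.

Step 12
Reactants: 21 (R)-but-3-yn-2-ol
Product: 22 (R)-3-[(4-methoxybenzyl)oxy]but-1-yne
Conditions: NaH, 4-methoxybenzyl chloride, Bu4NI (cat.), THF/DMF, 0 °C to rt
Reagents that add atoms: 4-methoxybenzyl chloride, COc1ccc(CCl)cc1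
Why: Williamson etherification at oxygen; the C–O bond at the stereocentre is not broken, so the (R) configuration (C3′ of the target) is kept.

Step 13
Reactants: 20 C7 ketone; 22 (R)-3-[(4-methoxybenzyl)oxy]but-1-yne
Product: 23 C7 alkynyl carbinol (C7 α-OH and β-alkynyl chain; C1 α-OTBDPS; C3′ O-PMB)
Conditions: 22, n-BuLi, THF, −78 °C; CeCl3; then 20, −78 °C; aq. NH4Cl work-up
Reagents that add atoms: none
Why: 1,2-Addition of a slim, weakly basic cerium acetylide should occur from the β-face, anti to both α-substituents that flank the carbonyl (C6 methyl and C1 silyloxy; steric and Felkin-type control agree), giving the C7 carbinol with OH α and the carbon chain β as in the target, while cerium suppresses enolisation and β-elimination of the lactone.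

Step 14
Reactants: 23 alkynyl carbinol silyl ether
Product: 24 C1,C7-cis-diol (both hydroxyls α)
Conditions: TBAF, AcOH, THF, rt to 40 °C
Reagents that add atoms: none
Why: Fluoride cleavage of the silyl ether, buffered with AcOH to protect the lactone α-centre; the PMB ether is untouched.

Step 15
Reactants: 24 cis-diol
Product: 25 C1 ketone with tertiary C7 α-OH
Conditions: IBX, DMSO, rt
Reagents that add atoms: none
Why: IBX oxidises the secondary C1 hydroxyl of a vicinal diol to the α-hydroxy ketone without glycol cleavage; the tertiary C7–OH cannot be oxidised.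

Step 16
Reactants: 25 α-hydroxy ketone
Product: 26 C1,C7-trans-diol (C1–OH β; C7–OH α)
Conditions: Me4NBH(OAc)3, MeCN/AcOH, −30 °C
Reagents that add atoms: none
Why: Evans–Saksena-type reduction: the α C7 hydroxyl binds the acyloxyborohydride and delivers hydride intramolecularly to the α-face of the C1 ketone, so the new C1–OH is β, i.e. C1 is inverted to the configuration of the target.

Step 17
Reactants: 26 trans-diol; 27 angelic acid
Product: 29 C1 angelate of 26 (tertiary propargylic C7–OH free), via mixed anhydride 28 (not isolated)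
Conditions: 27, 2,4,6-trichlorobenzoyl chloride, Et3N, toluene, rt; then 26, toluene, 80 °C
Reagents that add atoms: none
Why: Yamaguchi-type acylation through the mixed anhydride without DMAP is the established way to form angelates without Z to E isomerisation; only the secondary C1–OH should be acylated, the tertiary propargylic C7–OH being too hindered.

Step 18
Reactants: 29 angelate alkyne
Product: 31 O-PMB-protected target (C7 α-hydroxy ketone side chain), via alkylidene cyclic carbonate 30 (not isolated)
Conditions: AgOAc (10 mol %), DBU (20 mol %), CO2 (1 atm), MeCN, rt; then H2O, 40 °C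
Reagents that add atoms: carbon dioxide, O=C=O; water, O
Why: Silver-catalysed carboxylative cyclisation of a tertiary propargylic alcohol: the carbonate formed from the C7 oxygen and CO2 attacks the silver-activated alkyne 5-exo-dig, so oxygen is delivered to C1′ only, and hydrolysis with loss of CO2 gives the α-hydroxy ketone with CH2 at C2′; no stereocentre is touched.

Step 19
Reactants: 31 O-PMB-protected target
Product: 32 target, (3R,3aS,6S,7S,8S,8aR)-7-hydroxy-7-[(3R)-3-hydroxybutanoyl]-3,6-dimethyl-2-oxooctahydro-2H-cyclohepta[b]furan-8-yl (2Z)-2-methylbut-2-enoate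
Conditions: DDQ, CH2Cl2/pH 7 buffer, 0 °C
Reagents that add atoms: none
Why: Oxidative cleavage of the PMB ether under buffered neutral conditions should leave the angelate, the lactone, the tertiary α-ketol and the liberated β-hydroxy ketone intact.

**Compound list**

1 | benzyl acetoacetate | CC(=O)CC(=O)OCc1ccccc1 | starting material
2 | benzyl 2-diazo-3-oxobutanoate | CC(=O)C(=[N+]=[N-])C(=O)OCc1ccccc1 | intermediate
3 | benzyl 3-[(tert-butyldimethylsilyl)oxy]-2-diazobut-3-enoate | C=C(O[Si](C)(C)C(C)(C)C)C(=[N+]=[N-])C(=O)OCc1ccccc1 | intermediate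
4 | 2-methylfuran | Cc1ccco1 | starting material
5 | cis-divinylcyclopropane: benzyl 6-{1-[(tert-butyldimethylsilyl)oxy]ethenyl}-3-methyl-2-oxabicyclo[3.1.0]hex-3-ene-6-carboxylate, siloxyvinyl group endo (not isolated) | CC1=C[C@@H]2[C@H](O1)[C@]2(C(=O)OCc3ccccc3)C(=C)O[Si](C)(C)C(C)(C)C | intermediate
6 | silyl enol ether: benzyl (1S,5S)-3-[(tert-butyldimethylsilyl)oxy]-5-methyl-8-oxabicyclo[3.2.1]octa-2,6-diene-2-carboxylate (not isolated) | C[C@@]12CC(O[Si](C)(C)C(C)(C)C)=C(C(=O)OCc3ccccc3)[C@@H](O1)C=C2 | intermediate
7 | benzyl (1S,5S)-3-hydroxy-5-methyl-8-oxabicyclo[3.2.1]octa-2,6-diene-2-carboxylate (enol form of the β-keto ester; oxygen bridge between C2 and C6) | C[C@@]12CC(O)=C(C(=O)OCc3ccccc3)[C@@H](O1)C=C2 | intermediate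
8 | methyl (R)-lactate | C[C@@H](O)C(=O)OC | starting material
9 | methyl (2R)-2-[(trifluoromethanesulfonyl)oxy]propanoate | C[C@@H](OS(=O)(=O)C(F)(F)F)C(=O)OC | intermediate
10 | benzyl 2-[(2R)-1-methoxy-1-oxopropan-2-yl]-5-methyl-3-oxo-8-oxabicyclo[3.2.1]oct-6-ene-2-carboxylate; bridgeheads as in 7; quaternary C3 with α propanoate arm and β benzyl ester | C[C@@]12CC(=O)[C@@](C(=O)OCc3ccccc3)([C@@H](C)C(=O)OC)[C@@H](O1)C=C2 | intermediate
11 | C1,C7-exo,exo-diol of 10 (both OH α, syn to the oxygen bridge) | C[C@@]12CC(=O)[C@@](C(=O)OCc3ccccc3)([C@@H](C)C(=O)OC)[C@@H](O1)[C@@H](O)[C@H]2O | intermediate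
12 | C1-O-TBDPS ether of 11, C7–OH free | C[C@@]12CC(=O)[C@@](C(=O)OCc3ccccc3)([C@@H](C)C(=O)OC)[C@@H](O1)[C@@H](O[Si](c4ccccc4)(c5ccccc5)C(C)(C)C)[C@H]2O | intermediate
13 | bis(trimethylsilyl) ether: ring-opened cyclohept-5-en-4-one with C1 α-OTBDPS, C2 α-OSiMe3, C7 α-OSiMe3, quaternary C3 (not isolated) | CC(C)(C)[Si](c3ccccc3)(c4ccccc4)O[C@@H]1[C@H](O[Si](C)(C)C)[C@](C(=O)OCc5ccccc5)([C@@H](C)C(=O)OC)C(=O)C=C(C)[C@@H]1O[Si](C)(C)C | intermediate
14 | dihydroxy diester: 13 without the two SiMe3 groups (not isolated) | CC(C)(C)[Si](c3ccccc3)(c4ccccc4)O[C@@H]1[C@H](O)[C@](C(=O)OCc5ccccc5)([C@@H](C)C(=O)OC)C(=O)C=C(C)[C@@H]1O | intermediate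
15 | cis-fused lactone enone: C1 α-OTBDPS, α-lactone at C2/C3, C3 β-CO2Bn, C4 ketone, C5=C6 (6-methyl), C7 α-OH | CC(C)(C)[Si](c3ccccc3)(c4ccccc4)O[C@@H]1[C@@H]2OC(=O)[C@H](C)[C@]2(C(=O)OCc5ccccc5)C(=O)C=C(C)[C@@H]1O | intermediate
16 | β-keto acid: saturated analogue of 15 with C3–CO2H and C6 α-methyl (not isolated) | CC(C)(C)[Si](c3ccccc3)(c4ccccc4)O[C@@H]1[C@@H]2OC(=O)[C@H](C)[C@]2(C(=O)O)C(=O)C[C@H](C)[C@@H]1O | intermediate
17 | saturated lactone ketone: C1 α-OTBDPS, cis-fused α-lactone (C3–H β), C4 ketone, C6 α-methyl, C7 α-OH | CC(C)(C)[Si](c3ccccc3)(c4ccccc4)O[C@@H]1[C@@H]2OC(=O)[C@H](C)[C@@H]2C(=O)C[C@H](C)[C@@H]1O | intermediate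
18 | tosylhydrazone of 17 at C4 (not isolated) | CC(C)(C)[Si](c3ccccc3)(c4ccccc4)O[C@@H]1[C@@H]2OC(=O)[C@H](C)[C@@H]2C(=NNS(=O)(=O)c5ccc(C)cc5)C[C@H](C)[C@@H]1O | intermediate
19 | C4-deoxygenated lactone alcohol: C1 α-OTBDPS, C6 α-methyl, C7 α-OH | CC(C)(C)[Si](c3ccccc3)(c4ccccc4)O[C@@H]1[C@@H]2OC(=O)[C@H](C)[C@@H]2CC[C@H](C)[C@@H]1O | intermediate
20 | C7 ketone: C1 α-OTBDPS, C6 α-methyl, cis-fused α-lactone | CC(C)(C)[Si](c3ccccc3)(c4ccccc4)O[C@@H]1[C@@H]2OC(=O)[C@H](C)[C@@H]2CC[C@H](C)C1=O | intermediate
21 | (R)-but-3-yn-2-ol | C#C[C@@H](C)O | starting material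
22 | (R)-3-[(4-methoxybenzyl)oxy]but-1-yne | C#C[C@@H](C)OCc1ccc(OC)cc1 | intermediate
23 | C7 alkynyl carbinol: C7 α-OH, β-alkynyl chain with (R)-O-PMB at C3′, C1 α-OTBDPS | CC(C)(C)[Si](c3ccccc3)(c4ccccc4)O[C@@H]1[C@@H]2OC(=O)[C@H](C)[C@@H]2CC[C@H](C)[C@@]1(O)C#C[C@@H](C)OCc5ccc(OC)cc5 | intermediate
24 | C1,C7-cis-diol (C1–OH α, C7–OH α) | O[C@@H]1[C@@H]2OC(=O)[C@H](C)[C@@H]2CC[C@H](C)[C@@]1(O)C#C[C@@H](C)OCc3ccc(OC)cc3 | intermediate
25 | C1 ketone with C7 α-OH | O=C1[C@@H]2OC(=O)[C@H](C)[C@@H]2CC[C@H](C)[C@@]1(O)C#C[C@@H](C)OCc3ccc(OC)cc3 | intermediate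
26 | C1,C7-trans-diol (C1–OH β, C7–OH α) | O[C@H]1[C@@H]2OC(=O)[C@H](C)[C@@H]2CC[C@H](C)[C@@]1(O)C#C[C@@H](C)OCc3ccc(OC)cc3 | intermediate
27 | angelic acid, (Z)-2-methylbut-2-enoic acid | C/C=C(/C)C(=O)O | starting material
28 | mixed anhydride: (Z)-2-methylbut-2-enoic 2,4,6-trichlorobenzoic anhydride (not isolated) | C/C=C(/C)C(=O)OC(=O)c1c(Cl)cc(Cl)cc1Cl | intermediate
29 | C1 angelate of 26 | C/C=C(/C)C(=O)O[C@H]1[C@@H]2OC(=O)[C@H](C)[C@@H]2CC[C@H](C)[C@@]1(O)C#C[C@@H](C)OCc3ccc(OC)cc3 | intermediate
30 | alkylidene cyclic carbonate: spiro 1,3-dioxolan-2-one on C7 (C7–O α) with (Z)-exocyclic C1′=C2′ (not isolated) | C/C=C(/C)C(=O)O[C@H]1[C@@H]2OC(=O)[C@H](C)[C@@H]2CC[C@H](C)[C@]13OC(=O)O/C3=C\[C@@H](C)OCc4ccc(OC)cc4 | intermediate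
31 | O-PMB-protected target (C3′ O-PMB) | C/C=C(/C)C(=O)O[C@H]1[C@@H]2OC(=O)[C@H](C)[C@@H]2CC[C@H](C)[C@@]1(O)C(=O)C[C@@H](C)OCc3ccc(OC)cc3 | intermediate
32 | target: (3R,3aS,6S,7S,8S,8aR)-7-hydroxy-7-[(3R)-3-hydroxybutanoyl]-3,6-dimethyl-2-oxooctahydro-2H-cyclohepta[b]furan-8-yl (2Z)-2-methylbut-2-enoate | C/C=C(/C)C(=O)O[C@H]1[C@@H]2OC(=O)[C@H](C)[C@@H]2CC[C@H](C)[C@@]1(O)C(=O)C[C@@H](C)O | target

**Step count and risks**

Total step count: 19. Longest linear sequence: 17 (steps 1–3, 5–11, 13–19).

Steps most likely to fail: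

1. Step 3 (key step). What may go wrong: loss of enantioface control in the cyclopropanation, since a furan and a benzyl ester are less well matched to the chiral carboxylate ligands than the pyrroles, dienes and methyl esters for which this catalyst type works best. Fallback: let the enantiopure lactate fragment sort the stereochemistry. Setting out again from 3 and 4, achiral Rh2(OPiv)4 runs the same tandem reaction without induction, so that each of 5, 6 and 7 forms together with its mirror image: enantiomeric cyclopropane F1 rearranges to enantiomeric silyl enol ether F2 and fluoride then frees enantiomeric β-keto ester F3 in the same flask. Alkylation of racemic 7 with enantiopure 9 (NaH, THF, 0 °C to rt) should give 10 together with diastereomeric keto diester F4 that carries the mirror-image bicycle and the same (R)-arm. The two differ in relative configuration and should be separable by chromatography; the route is rejoined at 10.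

2. Step 9. What may go wrong: hydrogen delivery to the wrong face of C5=C6 (wrong C6 epimer), hydrogenolysis of the allylic C7–O bond before the double bond is saturated, or protonation of the enol at C3 from the wrong face. Fallback: remove the allylic alcohol first and place C6 next to a ketone. Setting out from 15, Dess–Martin oxidation should give ene-dione benzyl ester F5 in which C7 is a ketone. Hydrogenation and debenzylation (H2, Pd/C, then warming) pass through saturated diketo acid F6 to lactone diketone F7 whose C6 centre is now enolisable and can be equilibrated with Et3N or re-protonated kinetically. The less hindered C4 ketone alone should condense with TsNHNH2 to give mono-tosylhydrazone F8 which is reduced with catecholborane and then NaOAc·3H2O; the route is rejoined at 20.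

3. Step 18. What may go wrong: failure of the hindered tertiary alcohol to capture CO2, competing Meyer–Schuster-type isomerisation of the propargylic alcohol, or base-induced isomerisation of the angelate. Fallback: pre-formed carbonate and gold catalysis. Setting out from 29, Boc2O and DMAP should give tertiary tert-butyl carbonate F9 at the C7 oxygen. Ph3PAuNTf2 (monovalent gold, 2 mol %) in CH2Cl2 triggers 5-exo-dig attack of the carbonate carbonyl on the alkyne with loss of 2-methylpropene and gives the same alkylidene carbonate 30, here isolated. Hydrolysis (H2O, cat. Et3N) gives 31, where the route is rejoined.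

Further compounds
F1 | step 3 | enantiomeric cyclopropane | CC1=C[C@H]2[C@@H](O1)[C@@]2(C(=O)OCc3ccccc3)C(=C)O[Si](C)(C)C(C)(C)C
F2 | step 3 | enantiomeric silyl enol ether | C[C@]12CC(O[Si](C)(C)C(C)(C)C)=C(C(=O)OCc3ccccc3)[C@H](O1)C=C2
F3 | step 3 | enantiomeric β-keto ester | C[C@]12CC(O)=C(C(=O)OCc3ccccc3)[C@H](O1)C=C2
F4 | step 3 | diastereomeric keto diester | C[C@]12CC(=O)[C@](C(=O)OCc3ccccc3)([C@@H](C)C(=O)OC)[C@H](O1)C=C2
F5 | step 9 | ene-dione benzyl ester | CC(C)(C)[Si](c3ccccc3)(c4ccccc4)O[C@@H]1[C@@H]2OC(=O)[C@H](C)[C@]2(C(=O)OCc5ccccc5)C(=O)C=C(C)C1=O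
F6 | step 9 | saturated diketo acid | CC(C)(C)[Si](c3ccccc3)(c4ccccc4)O[C@@H]1[C@@H]2OC(=O)[C@H](C)[C@]2(C(=O)O)C(=O)C[C@H](C)C1=O
F7 | step 9 | lactone diketone | CC(C)(C)[Si](c3ccccc3)(c4ccccc4)O[C@@H]1[C@@H]2OC(=O)[C@H](C)[C@@H]2C(=O)C[C@H](C)C1=O
F8 | step 9 | mono-tosylhydrazone | CC(C)(C)[Si](c3ccccc3)(c4ccccc4)O[C@@H]1[C@@H]2OC(=O)[C@H](C)[C@@H]2C(=NNS(=O)(=O)c5ccc(C)cc5)C[C@H](C)C1=O
F9 | step 18 | tertiary tert-butyl carbonate | C/C=C(/C)C(=O)O[C@H]1[C@@H]2OC(=O)[C@H](C)[C@@H]2CC[C@H](C)[C@@]1(OC(=O)OC(C)(C)C)C#C[C@@H](C)OCc3ccc(OC)cc3
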